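The route rests on disconnecting the bond between the benzoyl carbonyl carbon and C6 of ring A (the phloroglucinol ring of the dihydrocoumarin). C6 lies between the oxygen-bearing C5 and C7 and para to C8a–O1; once C8 is blocked by bromine it is the only free carbon of ring A. In one operation the key step benzoylates C6 by Friedel–Crafts acylation and uses the new carbonyl, ortho to both methoxy groups, to direct cleavage of the C5 and C7 methyl ethers. Its precursor is (R)-8-bromo-5,7-dimethoxy-4-phenylchroman-2-one, from rhodium-catalysed asymmetric phenyl addition to 5,7-dimethoxycoumarin and C8 bromination; the bromine is finally exchanged for prenyl by Stille coupling.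

Key step: step 3

Remark on numbering and configuration: chroman-2-one numbering is used (O1, C2, C3, C4, C4a, C5 to C8, C8a), and ring A is the benzo ring. The stereocenter C4 of the target is (R) (priorities C4a > phenyl > C3 > H).

Assumption: the Rh/(R)-SEGPHOS catalyst is taken to add phenyl to 5,7-dimethoxycoumarin with the same facial sense as to unsubstituted coumarin, which corresponds to (4R). The (S) ligand would be used if the sense proved opposite.

Step 1
Reactants: 1 5,7-dimethoxycoumarin; 2 phenylboronic acid
Product: 3 (R)-5,7-dimethoxy-4-phenylchroman-2-one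
Conditions: Rh(acac)(C2H4)2 (3 mol %), (R)-SEGPHOS (3.3 mol %), PhB(OH)2 (5 equiv), dioxane/H2O 10:1, 60 °C
Reagents that add atoms: phenylboronic acid, OB(O)c1ccccc1
Why: Rhodium-catalysed asymmetric 1,4-addition of an arylboronic acid to a coumarin (Hayashi–Miyaura reaction): the phenyl–rhodium species bound to (R)-SEGPHOS should insert the C3=C4 bond from one enantioface and hydrolysis of the rhodium enolate releases the lactone, so the ligand sets C4 as (R).

Step 2
Reactants: 3 (R)-5,7-dimethoxy-4-phenylchroman-2-one; 4 N-bromosuccinimide
Product: 5 (R)-8-bromo-5,7-dimethoxy-4-phenylchroman-2-one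
Conditions: NBS (1.0 equiv), MeCN, 0 °C, dark
Reagents that add atoms: N-bromosuccinimide, O=C1CCC(=O)N1Br
Why: Electrophilic aromatic bromination should go to C8, which is ortho to the C7 methoxy group and para to the C5 methoxy group, whereas C6 is flanked by two methoxy groups, that at C5 being turned toward C6 by the peri C4 substituent, as in the C8-selective bromination of 5,7-dialkoxyflavans; the C4 stereocenter is not touched.

Step 3
Reactants: 5 (R)-8-bromo-5,7-dimethoxy-4-phenylchroman-2-one; 6 benzoyl chloride
Product: 9 (R)-6-benzoyl-8-bromo-5,7-dihydroxy-4-phenylchroman-2-one, via C6 ketone dimethyl ether 7 (not isolated), via bis(dibromoboryl) ether 8 (not isolated)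
Conditions: BzCl (1.2 equiv), AlCl3 (2.5 equiv), CH2Cl2, −10 to 0 °C; then BBr3 (4 equiv), same flask, −78 to 0 °C; aq. HCl work-up
Reagents that add atoms: benzoyl chloride, O=C(Cl)c1ccccc1
Why: Friedel–Crafts acylation: the benzoyl cation formed from benzoyl chloride and AlCl3 attacks C6 of ring A and loss of the proton gives ketone 7, whose carbonyl lies ortho to both methoxy groups and assists their cleavage by BBr3 to the bis(dibromoboryl) ether 8, which is hydrolysed on work-up. The closest known reaction type is the acylation of phloroglucinol methyl ethers with demethylation ortho to the new carbonyl group. No ring is closed and no stereocenter is formed; the C4 stereocenter is remote from the reacting carbon and should be kept by working at or below 0 °C. The step needs site selectivity for C6 over C8 and C-acylation over O-acylation: the first is secured because C8 carries bromine and C6 is the only unsubstituted carbon of ring A, the second because both phenols are still methyl ethers while the acylium ion is present. The lactone and the aryl bromide should survive because acylation of the activated C6 is expected to be faster at low temperature than acyl–oxygen cleavage or ipso attack at C8.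

Step 4
Reactants: 9 (R)-6-benzoyl-8-bromo-5,7-dihydroxy-4-phenylchroman-2-one; 10 tributyl(3-methylbut-2-en-1-yl)stannane
Product: 11 (R)-6-benzoyl-5,7-dihydroxy-8-(3-methylbut-2-en-1-yl)-4-phenylchroman-2-one
Conditions: Pd(PPh3)4 (10 mol %), prenylstannane (2 equiv), toluene, 100 °C, argon
Reagents that add atoms: tributyl(3-methylbut-2-en-1-yl)stannane, CCCC[Sn](CCCC)(CCCC)CC=C(C)C
Why: Stille cross-coupling: zerovalent palladium inserts into the C8–Br bond, the prenyl group is transferred from tin and reductive elimination at the less substituted allyl terminus should give the linear prenyl arene under neutral conditions that leave the lactone, the ketone, the free phenols and the C4 stereocenter untouched.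

Compound list
1 | 5,7-dimethoxycoumarin (5,7-dimethoxy-2H-chromen-2-one) | COc1cc(OC)c2ccc(=O)oc2c1 | starting material
2 | phenylboronic acid | OB(O)c1ccccc1 | starting material
3 | (R)-5,7-dimethoxy-4-phenylchroman-2-one | COc1cc(OC)c2c(c1)OC(=O)C[C@@H]2c1ccccc1 | intermediate
4 | N-bromosuccinimide | O=C1CCC(=O)N1Br | starting material
5 | (R)-8-bromo-5,7-dimethoxy-4-phenylchroman-2-one | COc1cc(OC)c2c(c1Br)OC(=O)C[C@@H]2c1ccccc1 | intermediate
6 | benzoyl chloride | O=C(Cl)c1ccccc1 | starting material
7 | (R)-6-benzoyl-8-bromo-5,7-dimethoxy-4-phenylchroman-2-one (C6 ketone dimethyl ether) | COc1c(C(=O)c3ccccc3)c(OC)c2c(c1Br)OC(=O)C[C@@H]2c1ccccc1 | intermediate (not isolated)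
8 | (R)-6-benzoyl-8-bromo-5,7-bis(dibromoboryloxy)-4-phenylchroman-2-one (bis(dibromoboryl) ether) | BrB(Br)Oc1c(C(=O)c3ccccc3)c(OB(Br)Br)c2c(c1Br)OC(=O)C[C@@H]2c1ccccc1 | intermediate (not isolated)
9 | (R)-6-benzoyl-8-bromo-5,7-dihydroxy-4-phenylchroman-2-one | Oc1c(C(=O)c3ccccc3)c(O)c2c(c1Br)OC(=O)C[C@@H]2c1ccccc1 | intermediate
10 | tributyl(3-methylbut-2-en-1-yl)stannane | CCCC[Sn](CCCC)(CCCC)CC=C(C)C | starting material
11 | (R)-6-benzoyl-5,7-dihydroxy-8-(3-methylbut-2-en-1-yl)-4-phenylchroman-2-one | CC(C)=CCc1c(O)c(C(=O)c2ccccc2)c(O)c2c1OC(=O)C[C@@H]2c1ccccc1 | target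

Total step count: 4. Longest linear sequence: 4 steps.

Steps most likely to fail

Step 3. What may go wrong: loss or migration of the C8 bromine under AlCl3 and the HCl formed, or Lewis-acid opening of the lactone followed by ring closure onto the C4 phenyl group, before acylation at the crowded C6 is complete. Fallback: it sets out from 5 and changes the acylation from an acylium ion on the dimethyl ether to a phenol-directed nitrile acylation on the free diol. Treatment of 5 with BBr3 (CH2Cl2, −78 to 0 °C) should give (R)-8-bromo-5,7-dihydroxy-4-phenylchroman-2-one F2. A Houben–Hoesch acylation with benzonitrile (N#Cc1ccccc1) and BCl3 in 1,2-dichloroethane (rt to 60 °C) then delivers the nitrile carbon from a boron-bound phenoxide to C6, the only free ortho carbon, to give the ketimine (R)-8-bromo-5,7-dihydroxy-6-[imino(phenyl)methyl]-4-phenylchroman-2-one F3. Brief hydrolysis with 2 M HCl converts it to the ketone, and the route is rejoined at 9.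

Step 4. What may go wrong: protodestannylation of the prenylstannane by the acidic chelated phenols, slow oxidative addition into the electron-rich, doubly ortho-substituted C–Br bond, and partial coupling at the branched allyl terminus. Fallback: it sets out from 9 and replaces the cross-coupling by removal of bromine and electrophilic prenylation of the phloroglucinol ring. Radical debromination (Bu3SnH, AIBN cat., toluene, 80 °C) should give (R)-6-benzoyl-5,7-dihydroxy-4-phenylchroman-2-one F4, in which C8 is the only unsubstituted carbon of ring A. C-Prenylation with prenyl bromide (CC(C)=CCBr) and DBU in THF at 0 °C, under anhydrous conditions that keep the lactone closed, should then give 11 directly.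

Step 1. What may go wrong: slow insertion at C4 of an electron-rich coumarin next to the peri C5 methoxy group, so that protodeboronation of the boronic acid outruns addition and the enantioselectivity erodes. Fallback: it sets out from 1 and 2 and separates carbon–carbon bond formation from stereocontrol. An oxidative boron-Heck arylation at C4 (Pd(OAc)2 10 mol %, 1,10-phenanthroline, O2 1 atm, DMF, 80 °C) should give 5,7-dimethoxy-4-phenylcoumarin F1. Asymmetric conjugate reduction with a ligated copper hydride (Cu(OAc)2·H2O 5 mol %, DTBM-SEGPHOS, (EtO)2MeSiH 1.2 equiv, t-BuOH, toluene, 0 °C) then sets C4 by hydride delivery. The ligand enantiomer is chosen to give (4R), the silane is limited to avoid reduction of the lactone, and the route is rejoined at 3.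

Further compounds
F1 | step 1 | 5,7-dimethoxy-4-phenylcoumarin | COc1cc(OC)c2c(-c3ccccc3)cc(=O)oc2c1
F2 | step 3 | (R)-8-bromo-5,7-dihydroxy-4-phenylchroman-2-one | Oc1cc(O)c2c(c1Br)OC(=O)C[C@@H]2c1ccccc1
F3 | step 3 | (R)-8-bromo-5,7-dihydroxy-6-[imino(phenyl)methyl]-4-phenylchroman-2-one | Oc1c(C(=N)c3ccccc3)c(O)c2c(c1Br)OC(=O)C[C@@H]2c1ccccc1
F4 | step 4 | (R)-6-benzoyl-5,7-dihydroxy-4-phenylchroman-2-one | Oc1c(C(=O)c3ccccc3)c(O)c2c(c1)OC(=O)C[C@@H]2c1ccccc1
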